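The earlier runs and the new flask were generated by integration for an exercise.

A small charge comes first: in the beta run, substrate is spent into target and other capture product, with second nucleophile present and gas held, and we ask whether the fraction spent per hour depends on the charge.

| setting | delta | beta | Saturday's | Friday's | Wednesday's | Monday's |
|---|---|---|---|---|---|---|
| substrate | 0.050 M | 0.025 M | 0.050 M | 0.050 M (fed, over 10 h) | 0.050 M | 0.050 M (fed, over 2.5 h) |
| second nucleophile | 0.125 M | 0.125 M | 0.125 M | 0.125 M | 0.125 M (fed, over 10 h) | 0.125 M |
| gas | 6.3 mM (held) | 6.3 mM (held) | 6.3 mM (held) | 6.3 mM (held) | 6.3 mM (held) | 6.3 mM (held) |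
| remark | run made earlier | run made earlier | everything together at the start | all else is in the flask from the start; the feed brings no volume worth counting | all else is in the flask from the start; the feed brings no volume worth counting | all else is in the flask from the start; the feed brings no volume worth counting |
| time |  |  | 25 h | 25 h | 25 h | 25 h |

| run | time / h | other capture product / % | target / % |
|---|---|---|---|
| delta | 1.33 | 12 | 2 |
| delta | 3.00 | 19 | 7 |
| delta | 6.00 | 32 | 11 |
| delta | 15.0 | 53 | 30 |
| beta | 0.333 | 3 | 0 |
| beta | 0.833 | 8 | 1 |
| beta | 1.50 | 10 | 3 |
| beta | 2.50 | 21 | 7 |

(readings scatter by 1.5 percentage points)

- the numbers in the tables scatter with a standard deviation of 1.5 percentage points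
- at the start none of the gas is in solution

* the flask that comes out highest in amount of other capture product, in percent of the substrate charged; "all alike" if 1.5 percentage points covers them all (Saturday's / Friday's / Wednesday's / Monday's / all alike)
* amount of other capture product at the end, in percent of the substrate charged, Saturday's
* amount of other capture product at the end, in percent of the substrate charged, Friday's
* amount of other capture product at the end, in percent of the substrate charged, Wednesday's
* amount of other capture product at the end, in percent of the substrate charged, Monday's

Counting spent substrate as the sum of the two products, we average the first-order constant over the last two readings of each run. Beta, with half of delta's substrate, gives 0.112 h⁻¹. Delta gives the spending constant, the fraction of unspent substrate going per hour, 0.106 h⁻¹, close to beta's. Its half-life is 6.54 h.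

Delta has Saturday's recipe, so it draws Saturday's curve. At the first delta reading, 1.33 h, other capture product holds a read share of 85.7% of the two products. Later the curve bends: between 6.00 h and 15.0 h the read share of what is added is 52.5%, lower than at the first reading. That is a read selectivity factor of 1.11 other capture product per target.

By our reckoning, Saturday's keeps 7.08% of its substrate at 25 h. A steady feed over 10 h leaves Friday's with 12.6% at that same time, by the same reckoning. Carrying the late share forward from the last delta reading, we put Saturday's at 60.0%, running toward a level of 63.7%. Friday's then holds more unspent substrate than Saturday's, so at the same late share we put Friday's 2.9 percentage points lower.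

The forecast gives 60% for Saturday's, 54% for Friday's, 42% for Wednesday's and 58% for Monday's, and names Saturday's highest. It holds that “Friday's loses the bonus and converts less”, and it sets Friday's 6 points lower, a wider gap than ours.

The flasks give 53.7% for Saturday's, 42.9% for Friday's, 47.7% for Wednesday's and 50.4% for Monday's, with Saturday's highest.

    substrate ⇌ intermediate (K = 0.0151, k = 3.30 × 10⁻⁵ s⁻¹)
    first nucleophile + intermediate → target (k = 2.91 L mol⁻¹ s⁻¹)
    second nucleophile + intermediate → other capture product (k = 0.0927 L mol⁻¹ s⁻¹)
    second nucleophile → decomposed reagent (k = 8.74 × 10⁻⁶ s⁻¹)
    gas ⇌ first nucleophile, rate k5*(csat - [first nucleophile]) (kL = 7.73 × 10⁻⁵ s⁻¹)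

With 0.106 h⁻¹, the substrate reckoning stands: at 25.0 h Saturday's holds 7.53% against our 7.08%, and Friday's 13.4% against our 12.6%. The split moved, though: at 25.0 h in Saturday's, intermediate goes to other capture product at 0.28 of its rate to target, below the 1.11 read from delta between 6.00 h and 15.0 h. At that time Saturday's holds 33.6% of its second nucleophile, which goes to decomposed reagent 15 times as fast as into other capture product.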